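The depside ester bond is cut to give a chlorinated ring A acid and benzyl olivetolate, and everything then rests on building ring B from acyclic carbon. Ring B carries its carboxyl on C1, oxygens on C2 and C4, and the pentyl chain on C6. This is exactly the pattern left when a malonate diester is annulated onto a 3-alken-2-one. In one operation dibenzyl malonate 1 and (E)-non-3-en-2-one 2, both purchased, form bonds C1–C6 (Michael) and C2–C3 (Claisen). The result is the fully substituted cyclohexanedione with its carboxyl already benzyl-protected. Mild oxidation gives the arene, whose unchelated O4 is acylated, and debenzylation ends the route.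

Key step: step 1

Remark on the chemistry: the target has no stereocentre. The sp3 centres of the non-aromatic ring B intermediates are racemic or epimerisable and are drawn without configuration. The dione is written in its diketo form although it should exist largely as an enol.

Step 1
Reactants: 1 dibenzyl malonate; 2 (E)-non-3-en-2-one
Product: 5 benzyl 2,4-dioxo-6-pentylcyclohexane-1-carboxylate, via sodium dibenzyl malonate 3 (not isolated), via Michael adduct 4 (not isolated)
Conditions: NaH (1.05 equiv), 1 (1.1 equiv), THF, 0 °C; then 2, 0 °C to reflux; cold 1 M HCl work-up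
Reagents that add atoms: none
Why: NaH converts 1 into the soft enolate 3, which adds 1,4 to the unhindered beta carbon C4 of enone 2 and forms ring B bond C1–C6 (Michael addition). Proton exchange, carried by the benzyloxide that the reaction itself liberates, opens access to the terminal CH3 enolate of adduct 4, which attacks one of the two equivalent benzyl esters and expels benzyloxide to form bond C2–C3 (intramolecular Claisen, Dieckmann-type condensation). The single ring closes in the 6-(enolendo)-exo-trig mode, a favoured geometry. This is the classical malonate/alkenone annulation to dihydroresorcylates, run here in an aprotic solvent so that no foreign alkoxide can exchange the benzyl ester, and it is pulled forward because 5, a vinylogous acid, is held as its sodium salt, which is why a full equivalent of base is used. The two sp3 centres C1 and C6 arise without control (C6 racemic, C1 epimerisable) and need none, since both become sp2 in step 2. Regiochemistry is secured by the substrate, because the internal CH2 enolate of 4 could only close a strained four-membered ring, so only the 2,4-dioxo/6-pentyl pattern can form.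

Step 2
Reactants: 5 benzyl 2,4-dioxo-6-pentylcyclohexane-1-carboxylate
Product: 7 benzyl 2,4-dihydroxy-6-pentylbenzoate, via C1 iodide 6 (not isolated)
Conditions: I2 (0.2 equiv), DMSO, 80 °C; aq. Na2S2O3 work-up
Reagents that add atoms: none
Why: This is an iodine-catalysed oxidative aromatisation (alpha-halogenation/dehydrohalogenation with DMSO as terminal oxidant), known for alkyl 6-alkyl-2,4-dioxocyclohexanecarboxylates, in which iodination of the doubly activated C1 gives 6, loss of HI across C1–C6 and tautomerisation give the resorcylate, and re-oxidation of HI to I2 by DMSO keeps hydrogen halide at trace level, so the benzyl ester is spared the acidolysis and decarboxylation that stoichiometric halogen in a hot amide solvent would invite.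

Step 3
Reactants: 8 5-propylbenzene-1,3-diol
Product: 9 1,3-dimethoxy-5-propylbenzene
Conditions: MeI (2.5 equiv), K2CO3, acetone, reflux
Reagents that add atoms: iodomethane, CI
Why: This is a double Williamson ether synthesis on an unhindered resorcinol, in which one methyl group ends as the 4-methoxy group of ring A and the other serves as directing and protecting group until step 7.

Step 4
Reactants: 9 1,3-dimethoxy-5-propylbenzene
Product: 11 2-chloro-1,3-dimethoxy-5-propylbenzene, via aryllithium 10 (not isolated)
Conditions: n-BuLi, THF, 0 °C to rt; then C2Cl6, −78 °C to rt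
Reagents that add atoms: hexachloroethane, ClC(Cl)(Cl)C(Cl)(Cl)Cl
Why: In this directed ortho-metalation the two methoxy groups cooperate to send lithium to the carbon between them, and chlorine transfer from C2Cl6 to 10 fixes the halogen at the future C3 of ring A, a position that direct electrophilic chlorination of a resorcylate could not be trusted to select over C5.

Step 5
Reactants: 11 2-chloro-1,3-dimethoxy-5-propylbenzene
Product: 12 2-bromo-4-chloro-3,5-dimethoxy-1-propylbenzene (bromine between the propyl group and a methoxy group)
Conditions: NBS (1.0 equiv), MeCN, 0 °C to rt, dark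
Reagents that add atoms: N-bromosuccinimide, O=C1CCC(=O)N1Br
Why: In this electrophilic aromatic bromination the two free ring positions of 11 are equivalent by symmetry and activated ortho/para by the methoxy groups, so one equivalent of NBS in a polar solvent (ionic rather than benzylic radical pathway) can lead only to 12.

Step 6
Reactants: 12 2-bromo-4-chloro-3,5-dimethoxy-1-propylbenzene
Product: 14 3-chloro-2,4-dimethoxy-6-propylbenzoic acid, via aryllithium 13 (not isolated)
Conditions: n-BuLi, THF, −78 °C; CO2; 1 M HCl
Reagents that add atoms: carbon dioxide, O=C=O
Why: Bromine–lithium exchange is followed by carboxylation, because exchange at C–Br is far faster than at C–Cl at −78 °C and the chlorine of 13 sits meta to lithium, so no aryne can form before CO2 traps the anion.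

Step 7
Reactants: 14 3-chloro-2,4-dimethoxy-6-propylbenzoic acid
Product: 15 3-chloro-2-hydroxy-4-methoxy-6-propylbenzoic acid
Conditions: BCl3 (2.5 equiv), CH2Cl2, −78 to 0 °C; H2O
Reagents that add atoms: none
Why: In this chelation-controlled aryl methyl ether cleavage boron is held between a carboxyl oxygen and the neighbouring 2-methoxy oxygen in a six-membered chelate, so chloride dealkylates only that methyl group while the unchelated 4-methoxy group stays intact at low temperature.

Step 8
Reactants: 15 3-chloro-2-hydroxy-4-methoxy-6-propylbenzoic acid; 7 benzyl 2,4-dihydroxy-6-pentylbenzoate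
Product: 17 benzyl 4-[(3-chloro-2-hydroxy-4-methoxy-6-propylbenzoyl)oxy]-2-hydroxy-6-pentylbenzoate, via mixed trifluoroacetic anhydride 16 (not isolated)
Conditions: (CF3CO)2O, toluene, rt
Reagents that add atoms: none
Why: In this depside esterification through a mixed trifluoroacetic anhydride, 16 acylates the only free phenol, O4 of 7, because the 2-hydroxyl groups of both partners are tied up in hydrogen bonds to their neighbouring carbonyl groups and are sterically flanked.

Step 9
Reactants: 17 benzyl 4-[(3-chloro-2-hydroxy-4-methoxy-6-propylbenzoyl)oxy]-2-hydroxy-6-pentylbenzoate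
Product: 18 4-[(3-chloro-2-hydroxy-4-methoxy-6-propylbenzoyl)oxy]-2-hydroxy-6-pentylbenzoic acid (target)
Conditions: H2 (1 atm), Pd/C (10 wt% Pd), EtOAc, rt, stopped after one equivalent of H2
Reagents that add atoms: none
Why: In this catalytic hydrogenolysis of a benzyl ester, benzylic C–O cleavage in neutral ethyl acetate without added base is much faster than reduction of the aryl C–Cl bond, so the chlorine, the aryl ester and the methyl ether should remain untouched.

Compound list
1 | dibenzyl malonate | O=C(CC(=O)OCc1ccccc1)OCc1ccccc1 | starting material
2 | (E)-non-3-en-2-one | CCCCC/C=C/C(C)=O | starting material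
3 | sodium dibenzyl malonate (sodium enolate of 1) | [Na+].O=C(OCc1ccccc1)[CH-]C(=O)OCc1ccccc1 | intermediate
4 | dibenzyl 2-(2-oxononan-4-yl)propanedioate (racemic) | CCCCCC(CC(C)=O)C(C(=O)OCc1ccccc1)C(=O)OCc1ccccc1 | intermediate
5 | benzyl 2,4-dioxo-6-pentylcyclohexane-1-carboxylate (racemic, enolisable) | CCCCCC1CC(=O)CC(=O)C1C(=O)OCc1ccccc1 | intermediate
6 | benzyl 1-iodo-2,4-dioxo-6-pentylcyclohexane-1-carboxylate (racemic) | CCCCCC1CC(=O)CC(=O)C1(C(=O)OCc2ccccc2)I | intermediate
7 | benzyl 2,4-dihydroxy-6-pentylbenzoate (benzyl olivetolate) | CCCCCc1cc(O)cc(O)c1C(=O)OCc1ccccc1 | intermediate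
8 | 5-propylbenzene-1,3-diol | CCCc1cc(O)cc(O)c1 | starting material
9 | 1,3-dimethoxy-5-propylbenzene | CCCc1cc(OC)cc(OC)c1 | intermediate
10 | (2,6-dimethoxy-4-propylphenyl)lithium | CCCc1cc(OC)c([Li])c(OC)c1 | intermediate
11 | 2-chloro-1,3-dimethoxy-5-propylbenzene | CCCc1cc(OC)c(Cl)c(OC)c1 | intermediate
12 | 2-bromo-4-chloro-3,5-dimethoxy-1-propylbenzene | CCCc1cc(OC)c(Cl)c(OC)c1Br | intermediate
13 | (3-chloro-2,4-dimethoxy-6-propylphenyl)lithium | CCCc1cc(OC)c(Cl)c(OC)c1[Li] | intermediate
14 | 3-chloro-2,4-dimethoxy-6-propylbenzoic acid | CCCc1cc(OC)c(Cl)c(OC)c1C(=O)O | intermediate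
15 | 3-chloro-2-hydroxy-4-methoxy-6-propylbenzoic acid | CCCc1cc(OC)c(Cl)c(O)c1C(=O)O | intermediate
16 | 3-chloro-2-hydroxy-4-methoxy-6-propylbenzoic trifluoroacetic anhydride | CCCc1cc(OC)c(Cl)c(O)c1C(=O)OC(=O)C(F)(F)F | intermediate
17 | benzyl 4-[(3-chloro-2-hydroxy-4-methoxy-6-propylbenzoyl)oxy]-2-hydroxy-6-pentylbenzoate | CCCCCc1cc(OC(=O)c2c(CCC)cc(OC)c(Cl)c2O)cc(O)c1C(=O)OCc1ccccc1 | intermediate
18 | 4-[(3-chloro-2-hydroxy-4-methoxy-6-propylbenzoyl)oxy]-2-hydroxy-6-pentylbenzoic acid | CCCCCc1cc(OC(=O)c2c(CCC)cc(OC)c(Cl)c2O)cc(O)c1C(=O)O | target

Total step count: 9.
Longest linear sequence: 7 steps (steps 3 to 9, from 8 to 18). The ring B branch contributes steps 1 and 2 and joins at step 8.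

Steps most likely to fail

Step 1. In the aprotic medium, proton shuttling between the malonate anion and the methyl ketone enolate may be slow. The sequence could then stall at the open-chain stage or revert by retro-Michael cleavage on prolonged heating.
- The fallback sets out from 2 and moves installation of the benzyl ester to after the ring closure.
- Compound 2 is annulated with dimethyl malonate under the long-established protic conditions (NaOMe, MeOH, reflux).
- This passes through dimethyl 2-(2-oxononan-4-yl)propanedioate F1 and gives methyl 2,4-dioxo-6-pentylcyclohexane-1-carboxylate F2.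
- Thermal ester exchange of this beta-keto ester with excess benzyl alcohol follows (toluene, reflux, methanol distilled out, acylketene pathway), and the route is rejoined at 5.

Step 2. The electron-rich arene, once formed, may be iodinated on the ring and so drain the catalyst. Slow loss of the benzyl ester followed by decarboxylation may also compete.
- The fallback sets out from 5 and replaces halogenation/elimination by dehydrogenation of a silyl dienol ether.
- Me3SiOSO2CF3 and Et3N in CH2Cl2 at 0 °C should give benzyl 6-pentyl-2,4-bis(trimethylsilyloxy)cyclohexa-1,3-diene-1-carboxylate F3.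
- DDQ in toluene at rt abstracts hydride from the sp3 part of the ring and gives benzyl 6-pentyl-2,4-bis(trimethylsilyloxy)benzoate F4.
- Dilute HCl in THF removes the silyl groups, and the route is rejoined at 7.

Step 9. Hydrodechlorination of ring A may compete with benzylic C–O cleavage, especially if the reaction is left beyond one equivalent of hydrogen.
- The fallback sets out from 17 and replaces reduction by Lewis-acid dealkylation, using BCl3 (3 equiv) and pentamethylbenzene as cation scavenger in CH2Cl2 at −78 to −20 °C.
- Boron chelated between the 2-hydroxyl oxygen of ring B and the ester carbonyl activates the O–benzyl bond.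
- The benzyl cation is captured by the scavenger, and the unchelated 4-methoxy group and the aryl ester are not dealkylated at this temperature.
- Aqueous work-up gives 18 directly.

Further compounds
F1 | step 1 | dimethyl 2-(2-oxononan-4-yl)propanedioate | CCCCCC(CC(C)=O)C(C(=O)OC)C(=O)OC
F2 | step 1 | methyl 2,4-dioxo-6-pentylcyclohexane-1-carboxylate | CCCCCC1CC(=O)CC(=O)C1C(=O)OC
F3 | step 2 | benzyl 6-pentyl-2,4-bis(trimethylsilyloxy)cyclohexa-1,3-diene-1-carboxylate | CCCCCC1CC(O[Si](C)(C)C)=CC(O[Si](C)(C)C)=C1C(=O)OCc1ccccc1
F4 | step 2 | benzyl 6-pentyl-2,4-bis(trimethylsilyloxy)benzoate | CCCCCc1cc(O[Si](C)(C)C)cc(O[Si](C)(C)C)c1C(=O)OCc1ccccc1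
F0 | step 9 | none | none
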